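**Retrosynthetic overview**
1. Target 14 comes from benzoylation of the secondary C6–OH of epoxy diol 13, which comes from face-selective epoxidation of the trisubstituted C8=C9 olefin of the trans-fused hydroazulene diol 12.
2. 12 comes from ring-closing olefin metathesis of the monocyclic diene-diol 11; this forms the C8–C9 bond and the seven-membered ring C1–C5–C6–C7–C8–C9–C10 in one operation.
3. Enabling feature: on the cyclopentane ring (C1–C5) the allyl arm on quaternary C1 (C10, C9) and the 2-methylallyl carbinol arm on C5 (C6, C7, C8 with its methyl) are trans-vicinal. C9 and C8 are therefore the ends of a nona-1,8-diene whose closure gives the trans-fused cycloheptene, and its trisubstituted olefin is the direct precursor of the epoxide.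
4. 11 comes from isopropyl addition to ketone 10 (sets C4). 10 comes from an anti-aldol of a regiodefined enolate with 3-methylbut-3-enal (sets C5, C6). The enolate comes from catalytic asymmetric conjugate methylation of 3-allylcyclopent-2-en-1-one (sets C1).
5. Ring order: cyclopentane (present from 1), cycloheptene (step 6), oxirane (step 7, sets C8 and C9).

Key step: step 6

Assumption: the antipode of the chiral carbene ligand in step 2 is chosen so that the (R)-quaternary centre results; daucane numbering (C1 angular-methyl carbon, C4 isopropyl carbinol carbon, C5 ring-fusion CH, C6 oxygenated CH, C8/C9 olefin or epoxide carbons, C10 CH2) is used for all compounds, monocyclic ones included.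

**Step 1**
Reactants: 1 3-ethoxycyclopent-2-en-1-one
Product: 3 3-allylcyclopent-2-en-1-one, via bromomagnesium alkoxide 2 (not isolated)
Conditions: allylMgBr (1.2 equiv), THF, 0 °C; then 1 M HCl, 0 °C
Reagents that add atoms: allylmagnesium bromide, C=CC[Mg]Br
Why: Stork–Danheiser sequence, in which 1,2-addition of the Grignard reagent to the vinylogous ester and acid-promoted hydrolysis with loss of ethanol should give the transposed 3-substituted enone; no stereocenter is formed.

**Step 2**
Reactants: 3 3-allylcyclopent-2-en-1-one
Product: 5 (R)-[(3-allyl-3-methylcyclopent-1-en-1-yl)oxy]trimethylsilane, via dimethylaluminium enolate 4 (not isolated)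
Conditions: Me3Al (1.5 equiv), Cu(OTf)2 (5 mol %), chiral sulfonate-bearing imidazolinium salt as carbene precursor (6 mol %), THF, −78 °C; then Me3SiOTf, −78 → 0 °C; non-aqueous work-up
Reagents that add atoms: trimethylaluminium, C[Al](C)C; trimethylsilyl trifluoromethanesulfonate, C[Si](C)(C)OS(=O)(=O)C(F)(F)F
Why: Copper-catalysed asymmetric conjugate addition of a trialkylaluminium to a β-substituted cyclopentenone, in which the chiral carbene–copper complex selects the enone face and so sets the quaternary centre C1 as (R), while silylation of the aluminium enolate fixes the enolate regiochemistry towards C5.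

**Step 3**
Reactants: 6 3-methylbut-3-en-1-ol
Product: 7 3-methylbut-3-enal
Conditions: Dess–Martin periodinane (1.1 equiv), CH2Cl2, 0 °C → rt; used at once as a cold solution
Reagents that add atoms: none
Why: Dess–Martin oxidation of the primary alcohol under non-basic conditions should give the β,γ-unsaturated aldehyde without migration of the double bond into conjugation.

**Step 4**
Reactants: 5 (R)-[(3-allyl-3-methylcyclopent-1-en-1-yl)oxy]trimethylsilane; 7 3-methylbut-3-enal
Product: 10 (2S,3R)-3-allyl-2-[(1S)-1-hydroxy-3-methylbut-3-en-1-yl]-3-methylcyclopentan-1-one, via lithium enolate 8 (not isolated), via dicyclohexylboron enolate 9 (not isolated)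
Conditions: MeLi (1.05 equiv), THF, 0 °C; (c-C6H11)2BCl, −78 °C; then 7, −78 → −20 °C; H2O2, pH 7 buffer, MeOH, 0 °C
Reagents that add atoms: none
Why: Boron-mediated aldol addition of the regiodefined (E)-enolate through a Zimmerman–Traxler chair should give the anti aldol (C6 S), and the aldehyde should approach the enolate face opposite to the larger allyl group on C1, which sets C5 (S) with the new side chain trans to the allyl arm.

**Step 5**
Reactants: 10 (2S,3R)-3-allyl-2-[(1S)-1-hydroxy-3-methylbut-3-en-1-yl]-3-methylcyclopentan-1-one
Product: 11 (1R,2S,3R)-3-allyl-2-[(1S)-1-hydroxy-3-methylbut-3-en-1-yl]-3-methyl-1-(propan-2-yl)cyclopentan-1-ol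
Conditions: i-PrMgCl (4 equiv), anhydrous CeCl3 (4 equiv), THF, −78 → 0 °C; then sat. aq. NH4Cl
Reagents that add atoms: isopropylmagnesium chloride, CC(C)[Mg]Cl
Why: 1,2-addition of an organocerium reagent, which suppresses enolisation and β-hydride reduction of the hindered ketone, should occur on the carbonyl face opposite to the C5 side chain (the exo face of the chelate between the C6 alkoxide and the C4 carbonyl), so that C4 is set as (R) with its hydroxyl cis to the side chain.

**Step 6**
Reactants: 11 (1R,2S,3R)-3-allyl-2-[(1S)-1-hydroxy-3-methylbut-3-en-1-yl]-3-methyl-1-(propan-2-yl)cyclopentan-1-ol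
Product: 12 (1R,4R,5S,6S)-dauc-8-ene-4,6-diol
Conditions: second-generation Grubbs catalyst RuCl2(=CHPh)(PCy3)(H2IMes) (5 mol %), CH2Cl2 (0.005 M), 40 °C, slow argon purge
Reagents that add atoms: none
Why: Ring-closing olefin metathesis: the ruthenium alkylidene should load on the unhindered allyl terminus (C9), add across the 1,1-disubstituted olefin of the 2-methylallyl arm to a ruthenacyclobutane and cyclorevert, so that C8 and C9 become doubly bonded and ethene is lost. The closest known reaction type is ring-closing metathesis of a monosubstituted with a 1,1-disubstituted olefin to give a trisubstituted cycloheptene fused to a five-membered ring, as used for hydroazulene terpenoids. One ring is closed, the seven-membered carbocycle C1–C5–C6–C7–C8–C9–C10, by intramolecular [2+2] cycloaddition and cycloreversion at ruthenium, with C8–C9 as the only new bond. No stereocenter is created; C1, C4, C5 and C6 are not touched, and the trans ring fusion follows from the trans arrangement of the two arms on C1 and C5. The step needs ring closure to win over cross-metathesis oligomerisation and over olefin migration; the two olefins of 11 can give no other ring, the quaternary C1 and the trans-vicinal arms hold C9 and C8 close (Thorpe–Ingold effect), and high dilution with removal of ethene does the rest. The free tertiary and secondary hydroxyls are tolerated by this catalyst class.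

**Step 7**
Reactants: 12 (1R,4R,5S,6S)-dauc-8-ene-4,6-diol
Product: 13 (1R,4R,5S,6S,8R,9S)-8,9-epoxydaucane-4,6-diol
Conditions: dimethyldioxirane (1.2 equiv, acetone solution), CH2Cl2, −20 → 0 °C
Reagents that add atoms: dimethyldioxirane, CC1(C)OO1
Why: Concerted, stereospecific oxygen transfer from the dioxirane to the electron-rich trisubstituted olefin should take place on the exposed face of the chair cycloheptene, anti to the axial angular methyl on C1 and syn to the C6 hydroxyl, which sets C8 (R) and C9 (S) together under neutral conditions that spare the acid-labile epoxide.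

**Step 8**
Reactants: 13 (1R,4R,5S,6S,8R,9S)-8,9-epoxydaucane-4,6-diol
Product: 14 (1R,4R,5S,6S,8R,9S)-8,9-epoxydaucane-4,6-diol 6-benzoate (target)
Conditions: BzCl (1.5 equiv), pyridine, DMAP (10 mol %), CH2Cl2, 0 °C → rt
Reagents that add atoms: benzoyl chloride, O=C(Cl)c1ccccc1
Why: DMAP-catalysed O-acylation should take place only at the secondary C6 hydroxyl, the tertiary C4 hydroxyl being too hindered, and the basic medium leaves the epoxide intact; no stereocenter is touched.

**Compound list**
1 | 3-ethoxycyclopent-2-en-1-one | CCOC1=CC(=O)CC1 | starting material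
2 | bromomagnesium 1-allyl-3-ethoxycyclopent-2-en-1-olate (racemic, not isolated) | CCOC1=CC(CC=C)(O[Mg]Br)CC1 | intermediate
3 | 3-allylcyclopent-2-en-1-one | C=CCC1=CC(=O)CC1 | intermediate
4 | dimethylaluminium (R)-3-allyl-3-methylcyclopent-1-en-1-olate (not isolated) | C[Al](C)OC1=C[C@@](C)(CC=C)CC1 | intermediate
5 | (R)-[(3-allyl-3-methylcyclopent-1-en-1-yl)oxy]trimethylsilane | C[Si](C)(C)OC1=C[C@@](C)(CC=C)CC1 | intermediate
6 | 3-methylbut-3-en-1-ol | CC(=C)CCO | starting material
7 | 3-methylbut-3-enal | CC(=C)CC=O | intermediate
8 | lithium (R)-3-allyl-3-methylcyclopent-1-en-1-olate (not isolated) | [Li]OC1=C[C@@](C)(CC=C)CC1 | intermediate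
9 | (R)-[(3-allyl-3-methylcyclopent-1-en-1-yl)oxy]dicyclohexylborane (not isolated) | C1CCCCC1B(OC2=C[C@@](C)(CC=C)CC2)C3CCCCC3 | intermediate
10 | (2S,3R)-3-allyl-2-[(1S)-1-hydroxy-3-methylbut-3-en-1-yl]-3-methylcyclopentan-1-one | O=C1CC[C@](C)(CC=C)[C@H]1[C@@H](O)CC(C)=C | intermediate
11 | (1R,2S,3R)-3-allyl-2-[(1S)-1-hydroxy-3-methylbut-3-en-1-yl]-3-methyl-1-(propan-2-yl)cyclopentan-1-ol | CC(C)[C@]1(O)CC[C@](C)(CC=C)[C@H]1[C@@H](O)CC(C)=C | intermediate
12 | (1R,4R,5S,6S)-dauc-8-ene-4,6-diol: trans-fused cyclopentane/cycloheptene, angular methyl on C1, hydroxyl and isopropyl on C4, hydroxyl on C6, methyl on olefinic C8 | CC(C)[C@]1(O)CC[C@]2(C)CC=C(C)C[C@H](O)[C@H]21 | intermediate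
13 | (1R,4R,5S,6S,8R,9S)-8,9-epoxydaucane-4,6-diol: epoxide oxygen on the face of H5 and the C6 oxygen, anti to the angular methyl | CC(C)[C@]1(O)CC[C@]2(C)C[C@@H]3O[C@]3(C)C[C@H](O)[C@H]21 | intermediate
14 | (1R,4R,5S,6S,8R,9S)-8,9-epoxydaucane-4,6-diol 6-benzoate (CNP0340059.1) | CC(C)[C@]1(O)CC[C@]2(C)C[C@@H]3O[C@]3(C)C[C@H](OC(=O)c3ccccc3)[C@H]21 | target

**Step count and risks**
Total step count: 8. Longest linear sequence: 7 steps (1 → 3 → 5 → 10 → 11 → 12 → 13 → 14); step 3 makes the aldehyde partner 7 from 6.

Three steps most likely to fail:

First, step 4 (aldol). The enolate may take a proton from the acidic β,γ-unsaturated aldehyde, which then isomerises to the conjugated enal and condenses with itself instead of adding; facial discrimination between allyl and methyl at C1 may also be modest. The fallback sets out from 5 and replaces the fragile aldehyde by one that cannot isomerise. The boron enolate (8, 9) is combined with 2-(2-methyl-1,3-dioxolan-2-yl)acetaldehyde F1, made from commercial ethyl 2-(2-methyl-1,3-dioxolan-2-yl)acetate with i-Bu2AlH in CH2Cl2 at −78 °C. This should give the ketal aldol (2S,3R)-3-allyl-2-[(1S)-1-hydroxy-2-(2-methyl-1,3-dioxolan-2-yl)ethyl]-3-methylcyclopentan-1-one F2. i-PrMgCl/CeCl3 as in step 5 should give the diol ketal F3, and PPTS in wet acetone should liberate the methyl ketone diol F4. Wittig methylenation (Ph3P=CH2 in excess, THF, 0 °C) of the methyl ketone then installs the 1,1-disubstituted olefin, and the route is rejoined at 11.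

Second, step 5 (isopropyl addition). The hindered ketone may be enolised or reduced by β-hydride transfer from the secondary organometallic, or the aldolate may undergo retro-aldol cleavage. The fallback sets out from 10 and changes the order, so that the C4 substituent is introduced as the less basic, non-reducing 2-propenyl group at a stage where no other olefin is left. Ring-closing metathesis of 10 (conditions of step 6) should give the trans-fused hydroxy ketone F5 (C4 ketone, C6 hydroxyl, C8=C9 olefin). Dimethyldioxirane (conditions of step 7) should give the epoxy ketone F6. 2-Propenylmagnesium bromide/CeCl3 (THF, −78 °C) should add to the ketone from the face opposite to C6 to give the isopropenyl carbinol F7. Homogeneous hydrogenation (H2, RhCl(PPh3)3, benzene) of the 1,1-disubstituted olefin then gives the isopropyl group, and the route is rejoined at 13.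

Third, step 2 (asymmetric conjugate addition). Facial discrimination by the catalyst on the five-membered enone may be insufficient, so that enantiopurity is eroded, or the skipped allyl olefin may migrate into conjugation. The fallback sets out from 3 and gives up catalyst control for a resolution. MeMgBr with CuBr·SMe2 (cat.) and Me3SiCl in THF at −78 °C should give the racemic silyl enol ether F8. The aldol of step 4 should give the racemic aldol F9 with the relative configuration of 10. The enantiomers are then separated by preparative chromatography on a chiral stationary phase, and the route is rejoined at 10.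

**Further compounds**
F1 | step 4 | 2-(2-methyl-1,3-dioxolan-2-yl)acetaldehyde | CC1(CC=O)OCCO1
F2 | step 4 | (2S,3R)-3-allyl-2-[(1S)-1-hydroxy-2-(2-methyl-1,3-dioxolan-2-yl)ethyl]-3-methylcyclopentan-1-one | O=C1CC[C@](C)(CC=C)[C@H]1[C@@H](O)CC2(C)OCCO2
F3 | step 4 | diol ketal: isopropyl adduct of F2 at C4, configuration as in 11 | CC(C)[C@]1(O)CC[C@](C)(CC=C)[C@H]1[C@@H](O)CC2(C)OCCO2
F4 | step 4 | methyl ketone diol: 11 with C8=O in place of the C8 methylene | CC(C)[C@]1(O)CC[C@](C)(CC=C)[C@H]1[C@@H](O)CC(C)=O
F5 | step 5 | trans-fused hydroxy ketone: ring-closed 10 with C4 ketone, C6 hydroxyl and C8=C9 olefin | O=C1CC[C@]2(C)CC=C(C)C[C@H](O)[C@H]21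
F6 | step 5 | epoxy hydroxy ketone: 8,9-epoxide of F5, oxygen anti to the angular methyl | O=C1CC[C@]2(C)C[C@@H]3O[C@]3(C)C[C@H](O)[C@H]21
F7 | step 5 | isopropenyl analogue of 13: prop-1-en-2-yl in place of isopropyl on C4, same spatial arrangement at all centres | C=C(C)[C@]1(O)CC[C@]2(C)C[C@@H]3O[C@]3(C)C[C@H](O)[C@H]21
F8 | step 2 | racemic [(3-allyl-3-methylcyclopent-1-en-1-yl)oxy]trimethylsilane | C[Si](C)(C)OC1=CC(C)(CC=C)CC1
F9 | step 2 | racemic aldol, 1:1 mixture of 10 and its enantiomer | O=C1CC[C@](C)(CC=C)[C@H]1[C@@H](O)CC(C)=C.O=C1CC[C@@](C)(CC=C)[C@@H]1[C@H](O)CC(C)=C
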